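The readings were computed on assumed constants.

At early times I compare the red and ochre runs by one number, since both are charged with 0.0180 M of free catalyst.

| flask | starting material | free catalyst | time |
|---|---|---|---|
| red | 0.600 M | 0.0180 M |  |
| ochre | 0.240 M | 0.0180 M |  |
| blue | 0.600 M | 0.0540 M |  |
| amber | 1.80 M | 0.0540 M | 190 s |

- red run (time / s: [product] / M): 24: 0.0598; 48: 0.1114; 71: 0.1617; 95: 0.2078; 120: 0.2566; 140: 0.2809; 170: 0.3243; 190: 0.3481
- ochre run (time / s: [product] / M): 24: 0.0297; 48: 0.0582; 71: 0.0764; 95: 0.0940; 120: 0.1078; 140: 0.1252; 170: 0.1433; 190: 0.1483
- blue run (time / s: [product] / M): 24: 0.1595; 48: 0.2816; 71: 0.3667; 95: 0.4286; 120: 0.4737; 140: 0.4964; 170: 0.5244; 190: 0.5391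

(readings scatter by 0.002 M)

1. the exponent of [starting material] in the starting rate at the charge of the red run (at the point where two percent of the starting material have become product) (one fixed amount of product, the same in the runs compared)
2. the exponent of [free catalyst] in the starting rate at the charge of the red run (at the point where two percent of the starting material have become product)
3. the ochre run starts with 0.360 M less of starting material than the red run, and with no product. Compared where both hold the same amount of starting material, once fifteen percent of what the ochre run was charged with has turned into product, is the ochre run faster, slower or alike (within a tenth)?
4. product in the amber run at 190 s, as a share of the starting material charged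

- Overall: starting material -> product, with free catalyst as catalyst.
- Constant volume, constant temperature.
- What is held in complexes is read along with the free species.
- An order is taken over about fifteen percent of the charge, up and down.

I divide each rate by the starting material held. This gives a specific rate, the pseudo-first-order constant of that stretch. Up to 48 s, the ochre run holds about 0.211 M on average and gives 0.00575 /s. Over the same stretch the red run gives 0.00426 /s, less than the ochre run, so the order in starting material lies below one.

Between 140 s and 190 s, the red run holds about 0.285 M and gives 0.00471 /s. The quotient of this late value and the ochre value is 0.819, and time has dropped out of it. I call it the retained activity, the late specific rate per catalyst charged over the fresh one at similar starting material. It is a reading, taken from product values that scatter by 0.002 M. Because it lies below one, I read the ochre run as faster at equal starting material.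

One number is not quite enough. Over its late stretch the red run still holds 0.285 M, more than the 0.211 M of the ochre run, so part of the gap may come from the order below one. The number also can't name what lowers the activity. Nor does it reach the amber run, whose charge of starting material is higher than that of any other run.

The forecast gives exponents of 0.65 in starting material and 1 in free catalyst, and 78% for the amber run. It calls the ochre run faster, holding that “ochre at equal substrate is fresher than red”. On that direction we agree. The other figures are the forecast's, and I reckon none of my own.

The simulation gives exponents of 0.56 and 0.99, 81.7% for the amber run, and the ochre run faster.

free catalyst + starting material ⇌ catalyst-substrate complex (0.5570 /M/s, 0.7560 /s); catalyst-substrate complex → product + free catalyst (1.240 /s); 2 free catalyst → 2 spent catalyst (0.05410 /M/s); catalyst-substrate complex + starting material ⇌ doubly bound catalyst, settled at all times (2.390 /M) At the point asked, the ochre rate is 1.3 times the red rate. I carry the retained activity to the blue run. Between 48 s and 95 s the blue run holds about 0.245 M and gives 0.0128 /s. Per catalyst charged, against the same ochre value, the retained activity of the blue run is 0.740.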